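**Plan**
1. Cuts: in each of the two identical quinone rings (C1=O, C2–OH, C3–alkyl, C4=O, C5–OMe, C6–CH3) the bonds C1–C6 and C4–C5 are cut and a C1–C4 bond is restored, giving a four-membered ring. The two C3–CH2 bonds to the chain are cut next, and the C2 hydroxyl is carried as a tert-butyl ether.
2. Forward: tridecanedioic acid is taken to the 1,13-dilithio chain. Methoxyallene is added to di-tert-butyl squarate (C4–C5). The chain is then joined at both ends with carbonyl transposition (C3–CH2). One heating expands both four-membered rings to the six-membered quinones (C1–C4 broken, C1–C6 made), and acid frees the hydroxyls.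
3. Enabling feature: C1–C4, with oxygen on C1, C2 and C4, are the skeleton of squaric acid with one oxygen exchanged for the chain. C5(OMe)=C6(CH3) is an α-methoxyallene seen through a proton shift (the allene CH2 becomes the C6 methyl), so the quinone oxidation level arises without an oxidant. The twofold symmetry about the chain lets both ends be worked at once.
4. Stereochemistry: the target has no stereocentre and no stereogenic double bond. The carbinol centres of the cyclobutenone intermediates arise as mixtures and are erased in the ring expansion.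

Key step: step 5

Remark: the linker is read as thirteen CH2 groups; di-tert-butyl squarate and methoxyallene are treated as purchasable.

**Step 1**
Reactants: 1 tridecanedioic acid
Product: 2 tridecane-1,13-diol
Conditions: BH3·THF, THF, 0 °C to rt; then H2O
Reagents that add atoms: none
Why: Borane reduction of a carboxylic acid should take both acid groups to primary alcohols, and the saturated chain offers nothing else to reduce.

**Step 2**
Reactants: 2 tridecane-1,13-diol
Product: 3 1,13-diiodotridecane
Conditions: I2, PPh3, imidazole, CH2Cl2, 0 °C to rt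
Reagents that add atoms: iodine, II
Why: Appel-type iodination should replace each primary hydroxyl by iodide through SN2 attack on the alkoxyphosphonium ion.

**Step 3**
Reactants: 4 methoxyallene; 5 di-tert-butyl squarate
Product: 8 2,3-di-tert-butoxy-4-(1-methoxypropa-1,2-dien-1-yl)-4-(trimethylsilyloxy)cyclobut-2-en-1-one (racemic), via 1-lithio-1-methoxyallene 6 (not isolated), via lithium alkoxide adduct 7 (not isolated)
Conditions: 4, n-BuLi, THF, −78 °C; added to 5, THF, −78 °C; then Me3SiCl, −78 to 0 °C; aq NaHCO3
Reagents that add atoms: chlorotrimethylsilane, C[Si](C)(C)Cl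
Why: Methoxyallene is lithiated at C1 and the allenyllithium adds 1,2 to one of the two equivalent squarate carbonyls (organolithium addition to a squaric ester), the tertiary alkoxide being trapped as its trimethylsilyl ether so that it can neither be acylated nor ionise in step 4; the carbinol centre is racemic and is erased in step 5.

**Step 4**
Reactants: 3 1,13-diiodotridecane; 8 (two equivalents)
Product: 12 1,13-bis[2-tert-butoxy-4-(1-methoxypropa-1,2-dien-1-yl)-3-oxo-4-(trimethylsilyloxy)cyclobut-1-en-1-yl]tridecane (mixture of diastereomers), via 1,13-dilithiotridecane 9 (not isolated), via bis(lithium alkoxide) 10 (not isolated), via bis(trifluoroacetate) 11 (not isolated)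
Conditions: 3, t-BuLi, Et2O/pentane, −78 °C to rt; then 8, THF, −78 °C; then (CF3CO)2O, 2,6-lutidine, −78 °C; aq NaHCO3
Reagents that add atoms: none
Why: Iodine–lithium exchange gives the α,ω-dilithioalkane, which adds 1,2 to the only carbonyl of two molecules of 8, and acylation of the new alkoxides (the silyl ethers cannot be acylated) lets trifluoroacetate leave with allylic transposition to a tert-butoxy-stabilised cation that sheds 2-methylpropene, a sequential organolithium addition to a squarate followed by anhydride-induced carbonyl transposition that puts the chain on the β-carbon and the ketone next to the tert-butoxy carbon; the carbinol centres are mixtures and are erased in step 5.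

**Step 5**
Reactants: 12
Product: 16 3,3'-(tridecane-1,13-diyl)bis(2-tert-butoxy-5-methoxy-6-methylcyclohexa-2,5-diene-1,4-dione), via bis(carbinol) 13 (not isolated), via bis(dienylketene) 14 (not isolated), via bis(o-quinone methide) 15 (not isolated)
Conditions: Bu4NF, AcOH, THF, −20 °C; then toluene, 80 °C, dilute
Reagents that add atoms: none
Why: Fluoride removes silicon, and on warming the σ-bond between the ketone carbon and the carbinol carbon of each cyclobutenone opens in a thermal 4π-electrocyclic (conrotatory) process to the dienylketene, the hydroxyl rotating outward and the allenyl group inward. The ketene carbon then bonds to the central allene carbon in a 6π-electrocyclic (disrotatory) closure, the only ring closure of the step, which turns each four-membered ring into a six-membered ring as an o-quinone methide. A proton shift from the ring hydroxyl to the exocyclic methylene (tautomerisation, carried by traces of acetic acid) should deliver the quinone with its C-methyl group, so no oxidant is needed. The closest known reaction type is the thermal ring expansion of 4-allenyl- and 4-alkenyl-4-oxycyclobutenones to o-quinone methides and hydroquinones (Moore rearrangement). No stereocentre is formed and the carbinol centres are destroyed. The step needs electrocyclisation onto the allene instead of addition of the enol hydroxyl to the ketene or intermolecular capture of the quinone methide; the outward rotation of the oxygen substituent, the internal hydroxyl that quenches the quinone methide and dilution secure this, and the substitution pattern was fixed in step 4.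

**Step 6**
Reactants: 16
Product: 17 3,3'-(tridecane-1,13-diyl)bis(2-hydroxy-5-methoxy-6-methylcyclohexa-2,5-diene-1,4-dione) (CNP0110425.0)
Conditions: CF3CO2H, CH2Cl2, 0 °C to rt
Reagents that add atoms: none
Why: Acidolysis of the tert-butyl vinylogous ester (SN1 loss of 2-methylpropene) should unmask each 2-hydroxyquinone while the methyl vinylogous ester, which cannot ionise, stays.

**Compound list**
1 | tridecanedioic acid | OC(=O)CCCCCCCCCCCC(O)=O | starting material
2 | tridecane-1,13-diol | OCCCCCCCCCCCCCO | intermediate
3 | 1,13-diiodotridecane | ICCCCCCCCCCCCCI | intermediate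
4 | methoxyallene (1-methoxypropa-1,2-diene) | COC=C=C | starting material
5 | di-tert-butyl squarate (3,4-di-tert-butoxycyclobut-3-ene-1,2-dione) | CC(C)(C)OC1=C(OC(C)(C)C)C(=O)C1=O | starting material
6 | 1-lithio-1-methoxyallene | [Li]C(OC)=C=C | intermediate
7 | lithium 2,3-di-tert-butoxy-1-(1-methoxypropa-1,2-dien-1-yl)-4-oxocyclobut-2-en-1-olate (racemic) | C=C=C(OC)C1(O[Li])C(OC(C)(C)C)=C(OC(C)(C)C)C1=O | intermediate
8 | 2,3-di-tert-butoxy-4-(1-methoxypropa-1,2-dien-1-yl)-4-(trimethylsilyloxy)cyclobut-2-en-1-one (racemic) | C=C=C(OC)C1(O[Si](C)(C)C)C(OC(C)(C)C)=C(OC(C)(C)C)C1=O | intermediate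
9 | 1,13-dilithiotridecane | [Li]CCCCCCCCCCCCC[Li] | intermediate
10 | dilithium salt of 1,13-bis[2,3-di-tert-butoxy-1-hydroxy-4-(1-methoxypropa-1,2-dien-1-yl)-4-(trimethylsilyloxy)cyclobut-2-en-1-yl]tridecane (mixture of diastereomers) | [Li]OC1(CCCCCCCCCCCCCC2(O[Li])C(OC(C)(C)C)=C(OC(C)(C)C)C2(O[Si](C)(C)C)C(OC)=C=C)C(OC(C)(C)C)=C(OC(C)(C)C)C1(O[Si](C)(C)C)C(OC)=C=C | intermediate
11 | bis(trifluoroacetate) of the diol corresponding to 10 (mixture of diastereomers) | FC(F)(F)C(=O)OC1(CCCCCCCCCCCCCC2(OC(=O)C(F)(F)F)C(OC(C)(C)C)=C(OC(C)(C)C)C2(O[Si](C)(C)C)C(OC)=C=C)C(OC(C)(C)C)=C(OC(C)(C)C)C1(O[Si](C)(C)C)C(OC)=C=C | intermediate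
12 | 1,13-bis[2-tert-butoxy-4-(1-methoxypropa-1,2-dien-1-yl)-3-oxo-4-(trimethylsilyloxy)cyclobut-1-en-1-yl]tridecane (racemic and meso forms) | C=C=C(OC)C1(O[Si](C)(C)C)C(=O)C(OC(C)(C)C)=C1CCCCCCCCCCCCCC1=C(OC(C)(C)C)C(=O)C1(O[Si](C)(C)C)C(OC)=C=C | intermediate
13 | 1,13-bis[2-tert-butoxy-4-hydroxy-4-(1-methoxypropa-1,2-dien-1-yl)-3-oxocyclobut-1-en-1-yl]tridecane (racemic and meso forms) | C=C=C(OC)C1(O)C(=O)C(OC(C)(C)C)=C1CCCCCCCCCCCCCC1=C(OC(C)(C)C)C(=O)C1(O)C(OC)=C=C | intermediate
14 | bis(dienylketene): tridecane-1,13-diyl chain carrying at each end C(=C(OH)–C(OMe)=C=CH2)–C(O-t-Bu)=C=O, ketenyl cis to allenyl | O=C=C(OC(C)(C)C)/C(CCCCCCCCCCCCC/C(C(OC(C)(C)C)=C=O)=C(\O)C(OC)=C=C)=C(/O)C(OC)=C=C | intermediate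
15 | 1,13-bis(2-tert-butoxy-6-hydroxy-5-methoxy-4-methylidene-3-oxocyclohexa-1,5-dien-1-yl)tridecane | C=C1C(=O)C(OC(C)(C)C)=C(CCCCCCCCCCCCCC2=C(OC(C)(C)C)C(=O)C(=C)C(OC)=C2O)C(O)=C1OC | intermediate
16 | 3,3'-(tridecane-1,13-diyl)bis(2-tert-butoxy-5-methoxy-6-methylcyclohexa-2,5-diene-1,4-dione) | COC1=C(C)C(=O)C(OC(C)(C)C)=C(CCCCCCCCCCCCCC2=C(OC(C)(C)C)C(=O)C(C)=C(OC)C2=O)C1=O | intermediate
17 | 3,3'-(tridecane-1,13-diyl)bis(2-hydroxy-5-methoxy-6-methylcyclohexa-2,5-diene-1,4-dione) | COC1=C(C)C(=O)C(O)=C(CCCCCCCCCCCCCC2=C(O)C(=O)C(C)=C(OC)C2=O)C1=O | target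

**Totals**
Total step count: 6. Longest linear sequence: 5 steps (steps 1, 2, 4, 5, 6); step 3 is the side branch.

**Steps most likely to fail**

Step 4. The two-fold carbonyl addition may stop at one end or be outrun by proton abstraction, and Wurtz-type coupling may erode the dilithio chain during the exchange, because the carbonyl of 8 is flanked by a quaternary carbon and a tert-butoxy carbon. The fallback sets out from 8 and returns at 16. The thirteen-carbon chain would be made from purchased 1,9-dibromononane and LiC≡CH·H2NCH2CH2NH2 in DMSO as trideca-1,12-diyne F1. n-BuLi should turn it into 1,13-dilithiotrideca-1,12-diyne F2, a slim and weakly basic nucleophile. Addition to two molecules of 8 and ionisation with (CF3CO)2O as in step 4 should give the bis(alkynylcyclobutenone) silyl ether F3. Bu4NF/AcOH should then give the dicarbinol F4, and heating as in step 5 the bis(alkynylquinone) F5. Hydrogenation over Pd/C in EtOAc would saturate both triple bonds and take the quinones to the bis-hydroquinone F6, which air or Ag2O returns to 16.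

Step 5. After desilylation the free alkoxyallenyl carbinol may cyclise under the basic fluoride conditions, or the quinone methide may be captured intermolecularly before the proton shift. The fallback sets out from 12 and returns at 16, with the order inverted. Compound 12 would be heated in toluene at 80 °C with the silyl ethers in place, the established mode for 4-silyloxy-4-allenylcyclobutenones, to give the bis(silyloxy o-quinone methide) F7. Bu4NF/AcOH at −78 °C would then remove silicon from a ring that is already six-membered; the phenoxide so formed is the dienolate of the methylquinone and should be protonated on carbon to give 16.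

Step 3. O-Silylation of the hindered tertiary alkoxide may be slow, leaving time for cyclisation onto the allene, reversal of the addition or a second addition. The fallback sets out from 3 and 5 and returns at 16; it gives up the allene and the carbonyl transposition for the normal mode of addition. Compound 9, made from 3 as in step 4, would be added to two equivalents of 5 and the adduct ionised with (CF3CO)2O to the bis(cyclobutenedione) F8. Purchased 2-bromo-1,1-dimethoxypropane should lose methanol with Me3SiOTf and i-Pr2NEt to give (Z)-2-bromo-1-methoxyprop-1-ene F9. t-BuLi at −78 °C would convert it into (1-methoxyprop-1-en-2-yl)lithium F10, in which lithium stands cis to methoxy. This should add to the more electrophilic carbonyl of each ring of F8, the one next to the tert-butoxy carbon, to give the bis(alkenylcarbinol) F11. Heating in toluene at 110 °C (4π opening, 6π closure, enolisation) should give the bis-hydroquinone F6, and Ag2O would oxidise it to 16.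

**Further compounds**
F1 | step 4 | trideca-1,12-diyne | C#CCCCCCCCCCC#C
F2 | step 4 | 1,13-dilithiotrideca-1,12-diyne | [Li]C#CCCCCCCCCCC#C[Li]
F3 | step 4 | 1,13-bis[2-tert-butoxy-4-(1-methoxypropa-1,2-dien-1-yl)-3-oxo-4-(trimethylsilyloxy)cyclobut-1-en-1-yl]trideca-1,12-diyne | C=C=C(OC)C1(O[Si](C)(C)C)C(=O)C(OC(C)(C)C)=C1C#CCCCCCCCCCC#CC1=C(OC(C)(C)C)C(=O)C1(O[Si](C)(C)C)C(OC)=C=C
F4 | step 4 | 1,13-bis[2-tert-butoxy-4-hydroxy-4-(1-methoxypropa-1,2-dien-1-yl)-3-oxocyclobut-1-en-1-yl]trideca-1,12-diyne | C=C=C(OC)C1(O)C(=O)C(OC(C)(C)C)=C1C#CCCCCCCCCCC#CC1=C(OC(C)(C)C)C(=O)C1(O)C(OC)=C=C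
F5 | step 4 | 3,3'-(trideca-1,12-diyne-1,13-diyl)bis(2-tert-butoxy-5-methoxy-6-methylcyclohexa-2,5-diene-1,4-dione) | COC1=C(C)C(=O)C(OC(C)(C)C)=C(C#CCCCCCCCCCC#CC2=C(OC(C)(C)C)C(=O)C(C)=C(OC)C2=O)C1=O
F6 | step 4 | 3,3'-(tridecane-1,13-diyl)bis(2-tert-butoxy-5-methoxy-6-methylbenzene-1,4-diol) | COc1c(C)c(O)c(OC(C)(C)C)c(CCCCCCCCCCCCCc2c(OC(C)(C)C)c(O)c(C)c(OC)c2O)c1O
F7 | step 5 | 1,13-bis[2-tert-butoxy-5-methoxy-4-methylidene-3-oxo-6-(trimethylsilyloxy)cyclohexa-1,5-dien-1-yl]tridecane | C=C1C(=O)C(OC(C)(C)C)=C(CCCCCCCCCCCCCC2=C(OC(C)(C)C)C(=O)C(=C)C(OC)=C2O[Si](C)(C)C)C(O[Si](C)(C)C)=C1OC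
F8 | step 3 | 1,13-bis(2-tert-butoxy-3,4-dioxocyclobut-1-en-1-yl)tridecane | CC(C)(C)OC1=C(CCCCCCCCCCCCCC2=C(OC(C)(C)C)C(=O)C2=O)C(=O)C1=O
F9 | step 3 | (Z)-2-bromo-1-methoxyprop-1-ene | CO/C=C(\Br)C
F10 | step 3 | (1-methoxyprop-1-en-2-yl)lithium, lithium cis to methoxy | CO/C=C(\[Li])C
F11 | step 3 | 1,13-bis{2-tert-butoxy-3-hydroxy-3-[(Z)-1-methoxyprop-1-en-2-yl]-4-oxocyclobut-1-en-1-yl}tridecane (mixture of diastereomers) | CO\C=C(C)/C1(O)C(=O)C(CCCCCCCCCCCCCC2=C(OC(C)(C)C)C(O)(/C(C)=C\OC)C2=O)=C1OC(C)(C)C
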